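## Retrosynthetic overview

1. The target, (2R,3R)-trans, is reached by reductive removal of a camphorsultam from the C9 acyl group of the finished stilbenyl benzodioxane. This is the only step after ring formation.
2. The 1,4-benzodioxane, the only ring made, comes from one biomimetic event: 8-O-4' phenoxyl radical cross-coupling of an N-sinapoyl sultam with intact, unprotected piceatannol, then oxa-Michael closure of the 3'-OH onto the quinone methide.
3. C8 is set by the auxiliary in the radical coupling, and C7 is relayed trans in the ring closure.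
4. The stilbene C=C is not disconnected: it arrives ready-made in piceatannol, and all three arene rings are bought.
5. The N-sinapoyl sultam comes from sinapic acid and (1R)-(+)-2,10-camphorsultam.

Notation: C7 is the ArCH–O carbon, C8 the O–CH carbon bearing C9, and C9 the side-chain carbonyl or CH2OH carbon.

Assumption: sinapic acid, piceatannol and both enantiomers of 2,10-camphorsultam are taken as catalogue chemicals, piceatannol being the dearest.

Assumption: the auxiliary is chosen on the non-chelated model for α-carbonyl radicals of N-acyl bornane-10,2-sultams (C=O anti to SO2, s-cis, attack anti to the pseudo-axial sulfonyl oxygen), which puts the new C8–O bond on the C8 Si face with the (2S)-sultam; if the sense proved opposite, the enantiomeric sultam would be used with nothing else changed.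

## Route

Step 1
Reactants: 1 sinapic acid, (E)-3-(4-hydroxy-3,5-dimethoxyphenyl)prop-2-enoic acid
Product: 2 O-acetylsinapic acid, (E)-3-(4-acetoxy-3,5-dimethoxyphenyl)prop-2-enoic acid
Conditions: Ac2O (2.5 equiv), pyridine, rt, 4 h; then H2O, rt, 1 h; 1 M HCl, filter
Reagents that add atoms: acetic anhydride, CC(=O)OC(C)=O
Why: Pyridine-promoted O-acetylation of the phenol (nucleophilic acyl substitution), the carboxyl mixed anhydride formed alongside being hydrolysed in the water quench; no stereocentre is involved and the E-alkene is untouched.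

Step 2
Reactants: 2 O-acetylsinapic acid; 3 (1R)-(+)-2,10-camphorsultam, (2S)-bornane-10,2-sultam
Product: 6 N-[(E)-3-(4-hydroxy-3,5-dimethoxyphenyl)prop-2-enoyl]-(2S)-bornane-10,2-sultam, via O-acetylsinapoyl chloride 4 (not isolated), via O-acetyl N-sinapoyl sultam 5 (not isolated)
Conditions: (COCl)2 (1.3 equiv), DMF (cat.), CH2Cl2, 0 °C → rt, evaporate; 3 (1.0 equiv), Et3N (2 equiv), DMAP (0.2 equiv), CH2Cl2, 0 °C → rt; then pyrrolidine (3 equiv), 0 °C, 30 min; 1 M HCl wash
Reagents that add atoms: none
Why: Acid chloride formation through the Vilsmeier chloroiminium and DMAP-catalysed N-acylation of the sultam N–H (standard N-enoyl sultam synthesis) are followed by chemoselective aminolysis of the aryl acetate, which is far more electrophilic than the conjugated imide, so the phenol is masked only while the acid chloride exists; no new stereocentre is formed.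

Step 3
Reactants: 6 N-sinapoyl-(2S)-bornane-10,2-sultam; 7 piceatannol, (E)-3,3',4',5-tetrahydroxystilbene
Product: 9 N-{[(2S,3R)-6-[(E)-2-(3,5-dihydroxyphenyl)ethenyl]-3-(4-hydroxy-3,5-dimethoxyphenyl)-2,3-dihydro-1,4-benzodioxin-2-yl]carbonyl}-(2S)-bornane-10,2-sultam (trans), via quinone methide 8 (not isolated)
Conditions: Ag2O (2.5 equiv), CH2Cl2–acetone 2:1, dark, 0 °C → rt; 7 (1.0 equiv) added over 6 h to 6 (1.5 equiv); filter through Celite; chromatography, then crystallisation of the major diastereomer
Reagents that add atoms: none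
Why: Proposed new method: Ag2O oxidises both phenols by one electron, the sinapoyl phenoxyl radical (spin at C8) and the piceatannol 4'-aryloxyl radical (the para-hydroxyl, stabilised through the stilbene) combine in an 8-O-4' radical–radical coupling on the C8 Si face, the Re face of the s-cis, C=O-anti-to-SO2 rotamer being screened by the pseudo-axial sulfonyl oxygen, to give quinone methide 8 with 8S, and the 3'-OH then adds to C7 anti to the bulky acyl sultam in a reversible oxa-Michael closure that delivers the thermodynamic trans ring (C7 R), so both stereocentres come from the auxiliary; the closest known chemistry is the silver oxide or silver carbonate coupling of catechols with coniferyl- and sinapyl-type phenols to trans-1,4-benzodioxanes and the sultam-controlled oxidative dimerisation of feruloyl amides, while the use of unprotected piceatannol and auxiliary control of an 8-O-4' heterocoupling are new.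

Step 4
Reactants: 9 trans-benzodioxane acyl sultam
Product: 10 5-[(E)-2-[(2R,3R)-3-(4-hydroxy-3,5-dimethoxyphenyl)-2-(hydroxymethyl)-2,3-dihydro-1,4-benzodioxin-6-yl]ethenyl]benzene-1,3-diol
Conditions: LiBH4 (6 equiv), THF–MeOH 20:1, 0 °C → rt, 3 h; 1 M HCl to pH 5
Reagents that add atoms: none
Why: Reductive cleavage of an N-acyl sultam, in which hydride adds to the exocyclic imide carbonyl, the sulfonamide anion leaves and the aldehyde is reduced at once to the primary alcohol; neither stereocentre is touched (the C2 descriptor changes from S to R only because CH2OH ranks below the ring carbon), the stilbene and aryl ethers are inert, the phenols only consume hydride, and the auxiliary is recovered.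

## Compound list

1 | sinapic acid | COc1cc(/C=C/C(=O)O)cc(OC)c1O | starting material
2 | O-acetylsinapic acid | COc1cc(/C=C/C(=O)O)cc(OC)c1OC(C)=O | intermediate
3 | (1R)-(+)-2,10-camphorsultam, (2S)-bornane-10,2-sultam | CC1(C)[C@H]2CC[C@@]13CS(=O)(=O)N[C@H]3C2 | starting material
4 | O-acetylsinapoyl chloride | COc1cc(/C=C/C(=O)Cl)cc(OC)c1OC(C)=O | intermediate
5 | N-(O-acetylsinapoyl)-(2S)-bornane-10,2-sultam | COc1cc(/C=C/C(=O)N2[C@H]3C[C@@H]4CC[C@@]3(CS2(=O)=O)C4(C)C)cc(OC)c1OC(C)=O | intermediate
6 | N-sinapoyl-(2S)-bornane-10,2-sultam | COc1cc(/C=C/C(=O)N2[C@H]3C[C@@H]4CC[C@@]3(CS2(=O)=O)C4(C)C)cc(OC)c1O | intermediate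
7 | piceatannol | Oc1cc(O)cc(/C=C/c2ccc(O)c(O)c2)c1 | starting material
8 | (8S)-8-O-4' quinone methide (2,6-dimethoxy-4-alkylidenecyclohexa-2,5-dienone, 3'-OH free) | COC1=CC(=C[C@H](Oc2ccc(/C=C/c3cc(O)cc(O)c3)cc2O)C(=O)N5[C@H]6C[C@@H]7CC[C@@]6(CS5(=O)=O)C7(C)C)C=C(OC)C1=O | intermediate
9 | (2S,3R)-trans-benzodioxane-2-carbonyl (2S)-bornane-10,2-sultam | COc1cc([C@H]2Oc3cc(/C=C/c4cc(O)cc(O)c4)ccc3O[C@@H]2C(=O)N5[C@H]6C[C@@H]7CC[C@@]6(CS5(=O)=O)C7(C)C)cc(OC)c1O | intermediate
10 | 5-[(E)-2-[(2R,3R)-3-(4-hydroxy-3,5-dimethoxyphenyl)-2-(hydroxymethyl)-2,3-dihydro-1,4-benzodioxin-6-yl]ethenyl]benzene-1,3-diol | COc1cc([C@H]2Oc3cc(/C=C/c4cc(O)cc(O)c4)ccc3O[C@@H]2CO)cc(OC)c1O | target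

## Step count and risks

Total steps: 4. Longest linear sequence: 4 (1 → 2 → 6 → 9 → 10).

**Step 3 (highest risk).** Piceatannol may self-couple through its stilbene, the other catechol oxygen may couple, or facial control may be modest. The fallback takes the stilbene out of the radical step and sets out from 6. Compound 6 is oxidised with Ag2O in the presence of bought 3,4-dihydroxybenzaldehyde, whose para-hydroxyl is the more acidic and which has no styrene carbon to couple through. The same auxiliary-controlled coupling and closure give the benzodioxane aldehyde imide F1. F1 is olefinated with the ylide from the known salt [3,5-bis(tert-butyldimethylsilyloxy)benzyl]triphenylphosphonium bromide F2, taken as a stock reagent (LiN(SiMe3)2, THF, −78 °C → 0 °C, one extra equivalent for the phenol). I2-catalysed Z-to-E equilibration gives the bis-silyl stilbene imide F3, and Bu4NF buffered with AcOH removes the silyl groups and returns to the route at 9.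

**Step 4.** The hydride conditions may epimerise C2 or open the ring through the para-phenoxide. The fallback sets out from 9 and separates cleavage from reduction. LiOH/H2O2 in THF–H2O at 0 °C hydrolyses the exocyclic imide carbonyl to the carboxylic acid F4 and returns the sultam. BH3·THF at 0 °C then reduces the acid, faster than it hydroborates the stilbene, and the route is rejoined at 10.

**Step 2.** The acetoxy acid chloride may transfer acetyl or oligomerise, or pyrrolidine may attack the imide. The fallback builds the enoyl unit by olefination and sets out from 3. Compound 3 is acylated with bromoacetyl bromide (NaH, THF, 0 °C) to the N-bromoacetyl sultam F5. PPh3 in toluene at 60 °C gives the phosphonium bromide F6, and aqueous NaOH gives the stabilised ylide F7. F7 is heated with bought syringaldehyde in toluene at 90 °C; the stabilised-ylide Wittig reaction tolerates the free phenol and gives the E-imide directly, rejoining the route at 6 with step 1 no longer needed.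

## Further compounds

F1 | step 3 | N-{[(2S,3R)-6-formyl-3-(4-hydroxy-3,5-dimethoxyphenyl)-2,3-dihydro-1,4-benzodioxin-2-yl]carbonyl}-(2S)-bornane-10,2-sultam | COc1cc([C@H]2Oc3cc(C=O)ccc3O[C@@H]2C(=O)N5[C@H]6C[C@@H]7CC[C@@]6(CS5(=O)=O)C7(C)C)cc(OC)c1O
F2 | step 3 | [3,5-bis(tert-butyldimethylsilyloxy)benzyl]triphenylphosphonium bromide | CC(C)(C)[Si](C)(C)Oc1cc(C[P+](c2ccccc2)(c2ccccc2)c2ccccc2)cc(O[Si](C)(C)C(C)(C)C)c1.[Br-]
F3 | step 3 | 3,5-bis-O-(tert-butyldimethylsilyl) ether of 9 | COc1cc([C@H]2Oc3cc(/C=C/c4cc(O[Si](C)(C)C(C)(C)C)cc(O[Si](C)(C)C(C)(C)C)c4)ccc3O[C@@H]2C(=O)N5[C@H]6C[C@@H]7CC[C@@]6(CS5(=O)=O)C7(C)C)cc(OC)c1O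
F4 | step 4 | (2S,3R)-6-[(E)-2-(3,5-dihydroxyphenyl)ethenyl]-3-(4-hydroxy-3,5-dimethoxyphenyl)-2,3-dihydro-1,4-benzodioxine-2-carboxylic acid | COc1cc([C@H]2Oc3cc(/C=C/c4cc(O)cc(O)c4)ccc3O[C@@H]2C(=O)O)cc(OC)c1O
F5 | step 2 | N-(bromoacetyl)-(2S)-bornane-10,2-sultam | O=C(CBr)N1[C@H]2C[C@@H]3CC[C@@]2(CS1(=O)=O)C3(C)C
F6 | step 2 | {2-oxo-2-[(2S)-bornane-10,2-sultam-N-yl]ethyl}triphenylphosphonium bromide | O=C(C[P+](c1ccccc1)(c1ccccc1)c1ccccc1)N1[C@H]2C[C@@H]3CC[C@@]2(CS1(=O)=O)C3(C)C.[Br-]
F7 | step 2 | N-[(triphenylphosphoranylidene)acetyl]-(2S)-bornane-10,2-sultam | O=C(C=P(c1ccccc1)(c1ccccc1)c1ccccc1)N1[C@H]2C[C@@H]3CC[C@@]2(CS1(=O)=O)C3(C)C
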